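The route rests on cutting the C9–C10 bond of ring B and re-joining C6 to oxygen, which turns the decalin into a six-membered lactone hung on a ring A cyclohexene. The feature used is the vicinal pair C9 (bearing C11) and quaternary C10 (bearing C20) beside C5: an allylic C6–O stereocentre next to the C5=C10 alkene can pass its chirality to C10. Heating the silyl ketene acetal of this lactone should, in one operation, form C9–C10, close ring B, set C10 and C9, and leave the C5=C6 alkene and the C11 carboxyl. The precursor is a cis-4-silyloxy-6-cyclohexenyl δ-lactone made from a ring A enol triflate and an enantiopure 3-silyloxyglutarate aldehyde.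

Key step: step 8

Remark: bicyclic compounds are named with labdane locants (C18 and C19 on C4, C20 on C10, C11 on C9) used only as a numbering system, syn and anti refer to the face of C20, and (3R)-3-(tert-butyldimethylsilyloxy)glutaric acid monomethyl ester is assumed to be a purchasable statin building block.

Step 1
Reactants: 1 2,2,6-trimethylcyclohexane-1,4-dione (racemic)
Product: 2 7,9,9-trimethyl-1,4-dioxaspiro[4.5]decan-8-one
Conditions: HOCH2CH2OH, TsOH (cat.), PhH, reflux, Dean–Stark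
Reagents that add atoms: ethylene glycol OCCO
Why: Acid-catalysed ketalization should take only the C4 carbonyl, because the C1 carbonyl lies between a quaternary and a tertiary carbon; the methyl-bearing stereocentre is racemic and is erased in step 2.

Step 2
Reactants: 2 7,9,9-trimethyl-1,4-dioxaspiro[4.5]decan-8-one
Product: 3 7,9,9-trimethyl-1,4-dioxaspiro[4.5]dec-7-en-8-yl trifluoromethanesulfonate
Conditions: LiN(i-Pr)2, THF, −78 to 0 °C; PhNTf2, 0 °C to rt
Reagents that add atoms: N-phenylbis(trifluoromethanesulfonimide) O=S(=O)(N(c1ccccc1)S(=O)(=O)C(F)(F)F)C(F)(F)F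
Why: Enol triflate formation: the ketone has a single alpha-hydrogen (C7), so enolization and O-sulfonylation can only give the tetrasubstituted enol triflate.

Step 3
Reactants: 4 (3R)-3-(tert-butyldimethylsilyloxy)-5-methoxy-5-oxopentanoic acid
Product: 5 methyl (3R)-3-(tert-butyldimethylsilyloxy)-5-hydroxypentanoate
Conditions: BH3·SMe2, THF, 0 °C to rt; MeOH
Reagents that add atoms: none
Why: Chemoselective borane reduction: borane reduces the carboxylic acid much faster than the ester, so only the acid terminus becomes the primary alcohol and C3 is untouched.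

Step 4
Reactants: 5 methyl (3R)-3-(tert-butyldimethylsilyloxy)-5-hydroxypentanoate
Product: 6 methyl (3R)-3-(tert-butyldimethylsilyloxy)-5-oxopentanoate
Conditions: Dess–Martin periodinane, NaHCO3, CH2Cl2, 0 °C to rt
Reagents that add atoms: none
Why: Dess–Martin oxidation under buffered, non-basic conditions should give the aldehyde without beta-elimination of the silyl ether.

Step 5
Reactants: 3 7,9,9-trimethyl-1,4-dioxaspiro[4.5]dec-7-en-8-yl trifluoromethanesulfonate; 6 methyl (3R)-3-(tert-butyldimethylsilyloxy)-5-oxopentanoate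
Product: 7 methyl (3R,5RS)-3-(tert-butyldimethylsilyloxy)-5-hydroxy-5-(7,9,9-trimethyl-1,4-dioxaspiro[4.5]dec-7-en-8-yl)pentanoate
Conditions: CrCl2 (4 equiv), NiCl2 (2 mol %), DMF, rt to 50 °C
Reagents that add atoms: none
Why: Nozaki–Hiyama–Kishi coupling: nickel-mediated formation of an alkenylchromium species from the enol triflate and its addition to the aldehyde in preference to the ester forms the C5–C6 bond; the new carbinol is not controlled and is corrected in steps 6 and 7.

Step 6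
Reactants: 7 methyl (3R,5RS)-3-(tert-butyldimethylsilyloxy)-5-hydroxy-5-(7,9,9-trimethyl-1,4-dioxaspiro[4.5]dec-7-en-8-yl)pentanoate
Product: 8 methyl (3R)-3-(tert-butyldimethylsilyloxy)-5-oxo-5-(7,9,9-trimethyl-1,4-dioxaspiro[4.5]dec-7-en-8-yl)pentanoate
Conditions: Dess–Martin periodinane, NaHCO3, CH2Cl2, rt
Reagents that add atoms: none
Why: Dess–Martin oxidation converts both carbinol epimers into one enone under conditions too mild to eliminate the beta-silyloxy group.

Step 7
Reactants: 8 methyl (3R)-3-(tert-butyldimethylsilyloxy)-5-oxo-5-(7,9,9-trimethyl-1,4-dioxaspiro[4.5]dec-7-en-8-yl)pentanoate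
Product: 10 (4R,6R)-4-(tert-butyldimethylsilyloxy)-6-(7,9,9-trimethyl-1,4-dioxaspiro[4.5]dec-7-en-8-yl)oxan-2-one, via hydroxy ester 9 (not isolated)
Conditions: (S)-Me-CBS (0.2 equiv), BH3·SMe2, THF, −30 °C; MeOH; then PPTS (cat.), PhMe, 40 °C
Reagents that add atoms: none
Why: Corey–Bakshi–Shibata reduction with the (S)-oxazaborolidine should deliver hydride to the ketone face that gives the (5R) carbinol, the cyclohexenyl group acting as the large substituent (reagent control), and mild acid then closes the cis δ-lactone by lactonization.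

Step 8
Reactants: 10 (4R,6R)-4-(tert-butyldimethylsilyloxy)-6-(7,9,9-trimethyl-1,4-dioxaspiro[4.5]dec-7-en-8-yl)oxan-2-one
Product: 13 (8R,9R,10S)-8-(tert-butyldimethylsilyloxy)-2,2-(ethylenedioxy)-12,13,14,15,16,17-hexanorlabd-5-en-11-oic acid, via silyl ketene acetal 11 (not isolated), via silyl ester 12 (not isolated)
Conditions: LiN(i-Pr)2, THF, −78 °C; t-BuMe2SiCl, DMPU, −78 °C to rt; PhMe, 110 °C (sealed); then K2CO3, MeOH–H2O, work-up at pH 4
Reagents that add atoms: none
Why: Deprotonation of 10 at C9 and silylation on oxygen give ketene acetal 11, whose C9=C11(OSi)–O–C6–C5=C10 array undergoes a suprafacial [3,3] shift on heating: C9–C10 forms, O–C6 breaks, the alkene moves to C5=C6 and silyl ester 12 results, which is hydrolysed to 13. The reaction type is the Ireland–Claisen rearrangement of an alkenyl lactone to a cycloalkenecarboxylic acid, which must pass through a boat because the C7–C8 bridge ties C6 to C9. Ring B closes in this shift as a six-membered carbocycle (C6 to C9 of the lactone plus C5 and C10), while the C11–O unit leaves the ring and becomes the exocyclic carboxyl. C10 is set by the C6 carbinol, since the alkene can reach C9 only across the lactone face that carries it, so the (6R) centre bonds C9 to the face of C10 that leaves C20 as in the target; C9 is set by the same bicyclic array with C11 anti to C20, which step 16 corrects. The selectivity needed is the [3,3] shift over beta-elimination of the C8 silyloxy group and over decomposition on long heating; the equatorial C8–O bond is poorly aligned with the enolate, the enolate is trapped cold, and the tert-butyldimethylsilyl ketene acetal should tolerate the temperature that the crowded boat (C20 on the inside) is expected to need.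

Step 9
Reactants: 13 (8R,9R,10S)-8-(tert-butyldimethylsilyloxy)-2,2-(ethylenedioxy)-12,13,14,15,16,17-hexanorlabd-5-en-11-oic acid
Product: 14 (8R,9S,10S)-8-(tert-butyldimethylsilyloxy)-2,2-(ethylenedioxy)-12,13,14,15,16,17-hexanorlabd-5-en-11-ol
Conditions: LiAlH4, THF, 0 to 40 °C
Reagents that add atoms: none
Why: Hydride reduction of the carboxylic acid gives the C11 primary alcohol and leaves the silyl ether and the ketal intact.

Step 10
Reactants: 14 (8R,9S,10S)-8-(tert-butyldimethylsilyloxy)-2,2-(ethylenedioxy)-12,13,14,15,16,17-hexanorlabd-5-en-11-ol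
Product: 15 (5R,8R,9S,10R)-8-(tert-butyldimethylsilyloxy)-2,2-(ethylenedioxy)-12,13,14,15,16,17-hexanorlabdan-11-ol
Conditions: [Ir(cod)(PCy3)(py)]PF6 (5 mol %), H2 (1 atm), CH2Cl2, rt
Reagents that add atoms: none
Why: Hydroxyl-directed hydrogenation with Crabtree's catalyst: the C11 hydroxyl lies on the face anti to C20, binds iridium and delivers hydrogen to that face of the hindered C5=C6 alkene, which sets H-5 anti to C20 (trans ring fusion).

Step 11
Reactants: 15 (5R,8R,9S,10R)-8-(tert-butyldimethylsilyloxy)-2,2-(ethylenedioxy)-12,13,14,15,16,17-hexanorlabdan-11-ol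
Product: 16 (5R,8R,9R,10R)-8-(tert-butyldimethylsilyloxy)-2,2-(ethylenedioxy)-12,13,14,15,16,17-hexanorlabdan-11-al
Conditions: Dess–Martin periodinane, NaHCO3, CH2Cl2, 0 °C
Reagents that add atoms: none
Why: Dess–Martin oxidation under buffered conditions gives the aldehyde without enolization at C9 or loss of the C8 silyloxy group.

Step 12
Reactants: 16 (5R,8R,9R,10R)-8-(tert-butyldimethylsilyloxy)-2,2-(ethylenedioxy)-12,13,14,15,16,17-hexanorlabdan-11-al
Product: 17 (5R,8R,9R,10R)-8-(tert-butyldimethylsilyloxy)-2,2-(ethylenedioxy)-13,14,15,16,17-pentanorlabd-11-ene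
Conditions: Ph3PCH3Br, KN(SiMe3)2, THF, 0 °C; then 16, −78 to 0 °C
Reagents that add atoms: methyltriphenylphosphonium bromide C[P+](c1ccccc1)(c1ccccc1)c1ccccc1.[Br-]
Why: Wittig methylenation with the non-stabilised ylide at low temperature should be faster than deprotonation at the hindered C9 and adds C12 as a vinyl group.

Step 13
Reactants: 17 (5R,8R,9R,10R)-8-(tert-butyldimethylsilyloxy)-2,2-(ethylenedioxy)-13,14,15,16,17-pentanorlabd-11-ene
Product: 19 (5R,8R,9R,10R)-8-(tert-butyldimethylsilyloxy)-2,2-(ethylenedioxy)-13,14,15,16,17-pentanorlabdan-12-ol, via alkylborane 18 (not isolated)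
Conditions: 9-BBN, THF, rt to 60 °C; then NaOH, H2O2, 0 °C to rt
Reagents that add atoms: hydrogen peroxide OO
Why: Hydroboration–oxidation places boron on the terminal C12 of the only alkene present (anti-Markovnikov), and alkaline peroxide gives the primary alcohol.

Step 14
Reactants: 19 (5R,8R,9R,10R)-8-(tert-butyldimethylsilyloxy)-2,2-(ethylenedioxy)-13,14,15,16,17-pentanorlabdan-12-ol
Product: 20 (5R,8R,9R,10R)-12-(benzyloxy)-8-(tert-butyldimethylsilyloxy)-2,2-(ethylenedioxy)-13,14,15,16,17-pentanorlabdane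
Conditions: NaH, BnBr, Bu4NI (cat.), THF–DMF, 0 °C to rt
Reagents that add atoms: benzyl bromide BrCc1ccccc1
Why: Williamson etherification gives a benzyl ether that survives fluoride, oxidation, base and ylide and is removed in step 19 by the reagent that reduces the C2 ketone.

Step 15
Reactants: 20 (5R,8R,9R,10R)-12-(benzyloxy)-8-(tert-butyldimethylsilyloxy)-2,2-(ethylenedioxy)-13,14,15,16,17-pentanorlabdane
Product: 21 (5R,8R,9R,10R)-12-(benzyloxy)-2,2-(ethylenedioxy)-13,14,15,16,17-pentanorlabdan-8-ol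
Conditions: Bu4NF, THF, 50 °C
Reagents that add atoms: none
Why: Fluoride-mediated desilylation frees the C8 alcohol; ketal and benzyl ether are inert.

Step 16
Reactants: 21 (5R,8R,9R,10R)-12-(benzyloxy)-2,2-(ethylenedioxy)-13,14,15,16,17-pentanorlabdan-8-ol
Product: 23 (5R,9S,10R)-12-(benzyloxy)-2,2-(ethylenedioxy)-13,14,15,16,17-pentanorlabdan-8-one, via C9-epimeric ketone 22 (not isolated)
Conditions: Pr4N[RuO4] (5 mol %), NMO, 4 Å sieves, CH2Cl2, rt; then NaOMe, MeOH, 40 °C
Reagents that add atoms: none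
Why: Ley–Griffith oxidation gives the C8 ketone, and methoxide then equilibrates C9 through the enolate to the epimer expected to be more stable, with the side chain equatorial and syn to C20 as in the target (thermodynamic epimerization); C11 carries no leaving group, so elimination cannot compete, and any minor epimer can be resubmitted.

Step 17
Reactants: 23 (5R,9S,10R)-12-(benzyloxy)-2,2-(ethylenedioxy)-13,14,15,16,17-pentanorlabdan-8-one
Product: 24 (5R,9R,10R)-12-(benzyloxy)-2,2-(ethylenedioxy)-13,14,15,16-tetranorlabd-8(17)-ene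
Conditions: Ph3PCH3Br, KOt-Bu, PhMe, 90 °C
Reagents that add atoms: methyltriphenylphosphonium bromide C[P+](c1ccccc1)(c1ccccc1)c1ccccc1.[Br-]
Why: Wittig methylenation of the hindered C8 ketone installs C17 as the exocyclic alkene, and the basic medium keeps C9 at its thermodynamic configuration until the alkene fixes it.

Step 18
Reactants: 24 (5R,9R,10R)-12-(benzyloxy)-2,2-(ethylenedioxy)-13,14,15,16-tetranorlabd-8(17)-ene
Product: 25 (5R,9R,10R)-12-(benzyloxy)-13,14,15,16-tetranorlabd-8(17)-en-2-one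
Conditions: PPTS, acetone–H2O, 60 °C
Reagents that add atoms: water O
Why: Mild acid-catalysed ketal hydrolysis releases the C2 ketone under conditions that should not isomerize the exocyclic alkene.

Step 19
Reactants: 25 (5R,9R,10R)-12-(benzyloxy)-13,14,15,16-tetranorlabd-8(17)-en-2-one
Product: 26 (2R,5R,9R,10R)-13,14,15,16-tetranorlabd-8(17)-ene-2,12-diol
Conditions: Li, NH3(l), THF, t-BuOH, −78 to −33 °C; NH4Cl
Reagents that add atoms: none
Why: Dissolving-metal reduction gives the thermodynamically preferred equatorial C2 alcohol, whereas hydride reagents would approach anti to the axial methyl groups on C4 and C10 and give the axial alcohol; the same conditions cleave the benzyl ether and leave the isolated alkene alone.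

Step 20
Reactants: 26 (2R,5R,9R,10R)-13,14,15,16-tetranorlabd-8(17)-ene-2,12-diol
Product: 28 (2R,5R,9R,10R)-12-iodo-2-(triethylsilyloxy)-13,14,15,16-tetranorlabd-8(17)-ene, via iodo alcohol 27 (not isolated)
Conditions: PPh3, I2, imidazole, CH2Cl2, 0 °C; then Et3SiCl, imidazole, rt
Reagents that add atoms: iodine II; chlorotriethylsilane CC[Si](Cl)(CC)CC
Why: Appel-type iodination is selective for the primary alcohol, and the secondary C2 alcohol is then silylated in the same flask.

Step 21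
Reactants: 29 ethyl 4-chloro-3-oxobutanoate
Product: 30 2-(trimethylsilyl)ethyl 4-chloro-3-oxobutanoate
Conditions: Me3SiCH2CH2OH, DMAP (cat.), PhMe, reflux with removal of EtOH
Reagents that add atoms: 2-(trimethylsilyl)ethanol C[Si](C)(C)CCO
Why: Thermal transesterification of a beta-keto ester through its acylketene exchanges ethyl for the fluoride-labile 2-(trimethylsilyl)ethyl group.

Step 22
Reactants: 30 2-(trimethylsilyl)ethyl 4-chloro-3-oxobutanoate
Product: 31 2-(trimethylsilyl)ethyl 4-acetoxy-3-oxobutanoate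
Conditions: KOAc, AcOH, DMF, 40 °C
Reagents that add atoms: potassium acetate CC(=O)[O-].[K+]
Why: SN2 displacement of the activated alpha-chloro ketone by acetate under buffered conditions introduces the C16 acetate.

Step 23
Reactants: 31 2-(trimethylsilyl)ethyl 4-acetoxy-3-oxobutanoate
Product: 32 2-(trimethylsilyl)ethyl (E)-4-acetoxy-3-(trifluoromethylsulfonyloxy)but-2-enoate
Conditions: Tf2O, aq. Me4NOH, PhMe, 5 °C
Reagents that add atoms: trifluoromethanesulfonic anhydride O=S(=O)(OS(=O)(=O)C(F)(F)F)C(F)(F)F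
Why: O-Triflation of the non-chelated tetramethylammonium enolate is expected to favour the (E)-enol triflate with the triflate anti to the ester; the geometry is checked and any (Z) isomer removed at this stage.

Step 24
Reactants: 28 (2R,5R,9R,10R)-12-iodo-2-(triethylsilyloxy)-13,14,15,16-tetranorlabd-8(17)-ene; 32 2-(trimethylsilyl)ethyl (E)-4-acetoxy-3-(trifluoromethylsulfonyloxy)but-2-enoate
Product: 34 2-(trimethylsilyl)ethyl (2R,5R,9R,10R,13Z)-16-acetoxy-2-(triethylsilyloxy)labda-8(17),13-dien-15-oate, via alkylzinc iodide 33 (not isolated)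
Conditions: Zn dust, LiCl, THF, 40 °C; then 32, PdCl2(dppf) (5 mol %), THF, rt to 50 °C
Reagents that add atoms: none
Why: Zinc insertion into the primary iodide followed by Negishi coupling with the enol triflate proceeds with retention of alkene geometry, so C12 ends trans to C15 and the acetoxymethyl group cis to the ester (13Z); ester, acetate, silyl ether and the 1,1-disubstituted alkene are tolerated by the organozinc.

Step 25
Reactants: 34 2-(trimethylsilyl)ethyl (2R,5R,9R,10R,13Z)-16-acetoxy-2-(triethylsilyloxy)labda-8(17),13-dien-15-oate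
Product: 35 (2R,5R,9R,10R,13Z)-16-acetoxy-2-hydroxylabda-8(17),13-dien-15-oic acid
Conditions: Bu4NF, THF, 0 °C to rt; work-up at pH 4
Reagents that add atoms: none
Why: Fluoride cleaves the 2-(trimethylsilyl)ethyl ester by beta-elimination and the triethylsilyl ether at silicon, under conditions expected to spare the allylic acetate and both alkenes.

Compound list

1 | 2,2,6-trimethylcyclohexane-1,4-dione (racemic) | CC1CC(=O)CC(C)(C)C1=O | starting material
2 | 7,9,9-trimethyl-1,4-dioxaspiro[4.5]decan-8-one (racemic) | CC1CC2(OCCO2)CC(C)(C)C1=O | intermediate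
3 | 7,9,9-trimethyl-1,4-dioxaspiro[4.5]dec-7-en-8-yl trifluoromethanesulfonate | CC1=C(OS(=O)(=O)C(F)(F)F)C(C)(C)CC2(OCCO2)C1 | intermediate
4 | (3R)-3-(tert-butyldimethylsilyloxy)-5-methoxy-5-oxopentanoic acid | COC(=O)C[C@H](O[Si](C)(C)C(C)(C)C)CC(=O)O | starting material
5 | methyl (3R)-3-(tert-butyldimethylsilyloxy)-5-hydroxypentanoate | COC(=O)C[C@H](O[Si](C)(C)C(C)(C)C)CCO | intermediate
6 | methyl (3R)-3-(tert-butyldimethylsilyloxy)-5-oxopentanoate | COC(=O)C[C@H](O[Si](C)(C)C(C)(C)C)CC=O | intermediate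
7 | methyl (3R,5RS)-3-(tert-butyldimethylsilyloxy)-5-hydroxy-5-(7,9,9-trimethyl-1,4-dioxaspiro[4.5]dec-7-en-8-yl)pentanoate | COC(=O)C[C@H](O[Si](C)(C)C(C)(C)C)CC(O)C1=C(C)CC2(OCCO2)CC1(C)C | intermediate
8 | methyl (3R)-3-(tert-butyldimethylsilyloxy)-5-oxo-5-(7,9,9-trimethyl-1,4-dioxaspiro[4.5]dec-7-en-8-yl)pentanoate | COC(=O)C[C@H](O[Si](C)(C)C(C)(C)C)CC(=O)C1=C(C)CC2(OCCO2)CC1(C)C | intermediate
9 | methyl (3R,5R)-3-(tert-butyldimethylsilyloxy)-5-hydroxy-5-(7,9,9-trimethyl-1,4-dioxaspiro[4.5]dec-7-en-8-yl)pentanoate | COC(=O)C[C@H](O[Si](C)(C)C(C)(C)C)C[C@@H](O)C1=C(C)CC2(OCCO2)CC1(C)C | intermediate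
10 | (4R,6R)-4-(tert-butyldimethylsilyloxy)-6-(7,9,9-trimethyl-1,4-dioxaspiro[4.5]dec-7-en-8-yl)oxan-2-one (cis lactone) | O=C1C[C@H](O[Si](C)(C)C(C)(C)C)C[C@@H](O1)C1=C(C)CC2(OCCO2)CC1(C)C | intermediate
11 | (4R,6R)-2,4-bis(tert-butyldimethylsilyloxy)-6-(7,9,9-trimethyl-1,4-dioxaspiro[4.5]dec-7-en-8-yl)-5,6-dihydro-4H-pyran | CC(C)(C)[Si](C)(C)OC1=C[C@H](O[Si](C)(C)C(C)(C)C)C[C@@H](O1)C1=C(C)CC2(OCCO2)CC1(C)C | intermediate
12 | tert-butyldimethylsilyl (8R,9R,10S)-8-(tert-butyldimethylsilyloxy)-2,2-(ethylenedioxy)-12,13,14,15,16,17-hexanorlabd-5-en-11-oate | CC(C)(C)[Si](C)(C)O[C@@H]1CC=C2C(C)(C)CC3(OCCO3)C[C@@]2(C)[C@H]1C(=O)O[Si](C)(C)C(C)(C)C | intermediate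
13 | (8R,9R,10S)-8-(tert-butyldimethylsilyloxy)-2,2-(ethylenedioxy)-12,13,14,15,16,17-hexanorlabd-5-en-11-oic acid (silyloxy syn, carboxyl anti to C20) | CC(C)(C)[Si](C)(C)O[C@@H]1CC=C2C(C)(C)CC3(OCCO3)C[C@@]2(C)[C@H]1C(=O)O | intermediate
14 | (8R,9S,10S)-8-(tert-butyldimethylsilyloxy)-2,2-(ethylenedioxy)-12,13,14,15,16,17-hexanorlabd-5-en-11-ol | CC(C)(C)[Si](C)(C)O[C@@H]1CC=C2C(C)(C)CC3(OCCO3)C[C@@]2(C)[C@H]1CO | intermediate
15 | (5R,8R,9S,10R)-8-(tert-butyldimethylsilyloxy)-2,2-(ethylenedioxy)-12,13,14,15,16,17-hexanorlabdan-11-ol (trans-fused) | CC(C)(C)[Si](C)(C)O[C@@H]1CC[C@@H]2C(C)(C)CC3(OCCO3)C[C@@]2(C)[C@H]1CO | intermediate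
16 | (5R,8R,9R,10R)-8-(tert-butyldimethylsilyloxy)-2,2-(ethylenedioxy)-12,13,14,15,16,17-hexanorlabdan-11-al | CC(C)(C)[Si](C)(C)O[C@@H]1CC[C@@H]2C(C)(C)CC3(OCCO3)C[C@@]2(C)[C@H]1C=O | intermediate
17 | (5R,8R,9R,10R)-8-(tert-butyldimethylsilyloxy)-2,2-(ethylenedioxy)-13,14,15,16,17-pentanorlabd-11-ene | CC(C)(C)[Si](C)(C)O[C@@H]1CC[C@@H]2C(C)(C)CC3(OCCO3)C[C@@]2(C)[C@H]1C=C | intermediate
18 | 9-[(5R,8R,9R,10R)-8-(tert-butyldimethylsilyloxy)-2,2-(ethylenedioxy)-13,14,15,16,17-pentanorlabdan-12-yl]-9-borabicyclo[3.3.1]nonane | CC(C)(C)[Si](C)(C)O[C@@H]1CC[C@@H]2C(C)(C)CC3(OCCO3)C[C@@]2(C)[C@H]1CCB4C5CCCC4CCC5 | intermediate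
19 | (5R,8R,9R,10R)-8-(tert-butyldimethylsilyloxy)-2,2-(ethylenedioxy)-13,14,15,16,17-pentanorlabdan-12-ol | CC(C)(C)[Si](C)(C)O[C@@H]1CC[C@@H]2C(C)(C)CC3(OCCO3)C[C@@]2(C)[C@H]1CCO | intermediate
20 | (5R,8R,9R,10R)-12-(benzyloxy)-8-(tert-butyldimethylsilyloxy)-2,2-(ethylenedioxy)-13,14,15,16,17-pentanorlabdane | CC(C)(C)[Si](C)(C)O[C@@H]1CC[C@@H]2C(C)(C)CC3(OCCO3)C[C@@]2(C)[C@H]1CCOCc4ccccc4 | intermediate
21 | (5R,8R,9R,10R)-12-(benzyloxy)-2,2-(ethylenedioxy)-13,14,15,16,17-pentanorlabdan-8-ol | O[C@@H]1CC[C@@H]2C(C)(C)CC3(OCCO3)C[C@@]2(C)[C@H]1CCOCc4ccccc4 | intermediate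
22 | (5R,9R,10R)-12-(benzyloxy)-2,2-(ethylenedioxy)-13,14,15,16,17-pentanorlabdan-8-one (side chain anti to C20) | O=C1CC[C@@H]2C(C)(C)CC3(OCCO3)C[C@@]2(C)[C@H]1CCOCc4ccccc4 | intermediate
23 | (5R,9S,10R)-12-(benzyloxy)-2,2-(ethylenedioxy)-13,14,15,16,17-pentanorlabdan-8-one (side chain syn to C20) | O=C1CC[C@@H]2C(C)(C)CC3(OCCO3)C[C@@]2(C)[C@@H]1CCOCc4ccccc4 | intermediate
24 | (5R,9R,10R)-12-(benzyloxy)-2,2-(ethylenedioxy)-13,14,15,16-tetranorlabd-8(17)-ene | C=C1CC[C@@H]2C(C)(C)CC3(OCCO3)C[C@@]2(C)[C@@H]1CCOCc4ccccc4 | intermediate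
25 | (5R,9R,10R)-12-(benzyloxy)-13,14,15,16-tetranorlabd-8(17)-en-2-one | C=C1CC[C@@H]2C(C)(C)CC(=O)C[C@@]2(C)[C@@H]1CCOCc3ccccc3 | intermediate
26 | (2R,5R,9R,10R)-13,14,15,16-tetranorlabd-8(17)-ene-2,12-diol (C2 hydroxyl equatorial) | C=C1CC[C@@H]2C(C)(C)C[C@@H](O)C[C@@]2(C)[C@@H]1CCO | intermediate
27 | (2R,5R,9R,10R)-12-iodo-13,14,15,16-tetranorlabd-8(17)-en-2-ol | C=C1CC[C@@H]2C(C)(C)C[C@@H](O)C[C@@]2(C)[C@@H]1CCI | intermediate
28 | (2R,5R,9R,10R)-12-iodo-2-(triethylsilyloxy)-13,14,15,16-tetranorlabd-8(17)-ene | C=C1CC[C@@H]2C(C)(C)C[C@@H](O[Si](CC)(CC)CC)C[C@@]2(C)[C@@H]1CCI | intermediate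
29 | ethyl 4-chloro-3-oxobutanoate | CCOC(=O)CC(=O)CCl | starting material
30 | 2-(trimethylsilyl)ethyl 4-chloro-3-oxobutanoate | C[Si](C)(C)CCOC(=O)CC(=O)CCl | intermediate
31 | 2-(trimethylsilyl)ethyl 4-acetoxy-3-oxobutanoate | C[Si](C)(C)CCOC(=O)CC(=O)COC(C)=O | intermediate
32 | 2-(trimethylsilyl)ethyl (E)-4-acetoxy-3-(trifluoromethylsulfonyloxy)but-2-enoate | C[Si](C)(C)CCOC(=O)/C=C(\COC(C)=O)OS(=O)(=O)C(F)(F)F | intermediate
33 | [(2R,5R,9R,10R)-2-(triethylsilyloxy)-13,14,15,16-tetranorlabd-8(17)-en-12-yl]zinc iodide | C=C1CC[C@@H]2C(C)(C)C[C@@H](O[Si](CC)(CC)CC)C[C@@]2(C)[C@@H]1CC[Zn]I | intermediate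
34 | 2-(trimethylsilyl)ethyl (2R,5R,9R,10R,13Z)-16-acetoxy-2-(triethylsilyloxy)labda-8(17),13-dien-15-oate | C=C1CC[C@@H]2C(C)(C)C[C@@H](O[Si](CC)(CC)CC)C[C@@]2(C)[C@@H]1CC/C(=C/C(=O)OCC[Si](C)(C)C)COC(C)=O | intermediate
35 | (2R,5R,9R,10R,13Z)-16-acetoxy-2-hydroxylabda-8(17),13-dien-15-oic acid | C=C1CC[C@@H]2C(C)(C)C[C@@H](O)C[C@@]2(C)[C@@H]1CC/C(=C/C(=O)O)COC(C)=O | target

Total step count: 25. Longest linear sequence: 20 steps (from 1 through steps 1, 2, 5 to 20, 24 and 25).

Steps most likely to fail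

Step 8. Beta-elimination of the C8 silyloxy group during enolization, or ionization and decomposition of the ketene acetal during the long heating that the crowded boat requires, may outrun the sigmatropic shift. The fallback builds the same octalin by cycloaddition; it sets out from 3 and comes back at 14. Stille coupling of 3 with tributyl(vinyl)stannane (Pd(PPh3)4, LiCl, THF, reflux) would give 7,9,9-trimethyl-8-vinyl-1,4-dioxaspiro[4.5]dec-7-ene F1. Diels–Alder reaction of this diene with methyl (E)-3-(benzoyloxy)acrylate, promoted by a chiral oxazaborolidinium Lewis acid (or run at high pressure and followed by resolution of the derived acid), would form C9–C10 and C7–C8 together. The ester should bond at C9 next to C10, the endo mode should place it anti to C20, and the (E)-dienophile should place the C8 oxygen trans to it, to give methyl (8R,9R,10S)-8-(benzoyloxy)-2,2-(ethylenedioxy)-12,13,14,15,16,17-hexanorlabd-5-en-11-oate F2. K2CO3 in MeOH would give methyl (8R,9R,10S)-2,2-(ethylenedioxy)-8-hydroxy-12,13,14,15,16,17-hexanorlabd-5-en-11-oate F3. Silylation (t-BuMe2SiCl, imidazole) would give methyl (8R,9R,10S)-8-(tert-butyldimethylsilyloxy)-2,2-(ethylenedioxy)-12,13,14,15,16,17-hexanorlabd-5-en-11-oate F4, and LiAlH4 would reduce it to 14.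

Step 5. Slow oxidative addition of nickel into the fully substituted, doubly flanked enol triflate may let reduction or homocoupling of the triflate and decay of the beta-silyloxy aldehyde win. The fallback makes the alkenyl nucleophile by a Shapiro reaction; it sets out from 2 and comes back at 7. Condensation of 2 with 2,4,6-triisopropylbenzenesulfonyl hydrazide would give N'-(7,9,9-trimethyl-1,4-dioxaspiro[4.5]decan-8-ylidene)-2,4,6-triisopropylbenzenesulfonohydrazide F5. Treatment with n-BuLi (THF, −78 to 0 °C) would give (7,9,9-trimethyl-1,4-dioxaspiro[4.5]dec-7-en-8-yl)lithium F6, which would be added to aldehyde 6 at −78 °C (after transmetalation with CeCl3 if attack on the ester competes) to give 7.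

Step 7. Hydride delivery to the twisted, doubly ortho-substituted enone may be sluggish and poorly face-selective under external reagent control. The fallback uses internal delivery from the C3 oxygen; it sets out from 8 and comes back at 10. HF·pyridine would give methyl (3R)-3-hydroxy-5-oxo-5-(7,9,9-trimethyl-1,4-dioxaspiro[4.5]dec-7-en-8-yl)pentanoate F7. Evans–Saksena reduction (Me4NBH(OAc)3, MeCN–AcOH, −30 °C) would give the anti diol methyl (3R,5R)-3,5-dihydroxy-5-(7,9,9-trimethyl-1,4-dioxaspiro[4.5]dec-7-en-8-yl)pentanoate F8. PPTS would close (4R,6R)-4-hydroxy-6-(7,9,9-trimethyl-1,4-dioxaspiro[4.5]dec-7-en-8-yl)oxan-2-one F9, and t-BuMe2SiCl with imidazole would return 10.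

Further compounds

F1 | step 8 | 7,9,9-trimethyl-8-vinyl-1,4-dioxaspiro[4.5]dec-7-ene | C=CC1=C(C)CC2(OCCO2)CC1(C)C
F2 | step 8 | methyl (8R,9R,10S)-8-(benzoyloxy)-2,2-(ethylenedioxy)-12,13,14,15,16,17-hexanorlabd-5-en-11-oate | O=C(O[C@@H]1CC=C2C(C)(C)CC3(OCCO3)C[C@@]2(C)[C@H]1C(=O)OC)c1ccccc1
F3 | step 8 | methyl (8R,9R,10S)-2,2-(ethylenedioxy)-8-hydroxy-12,13,14,15,16,17-hexanorlabd-5-en-11-oate | O[C@@H]1CC=C2C(C)(C)CC3(OCCO3)C[C@@]2(C)[C@H]1C(=O)OC
F4 | step 8 | methyl (8R,9R,10S)-8-(tert-butyldimethylsilyloxy)-2,2-(ethylenedioxy)-12,13,14,15,16,17-hexanorlabd-5-en-11-oate | CC(C)(C)[Si](C)(C)O[C@@H]1CC=C2C(C)(C)CC3(OCCO3)C[C@@]2(C)[C@H]1C(=O)OC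
F5 | step 5 | N'-(7,9,9-trimethyl-1,4-dioxaspiro[4.5]decan-8-ylidene)-2,4,6-triisopropylbenzenesulfonohydrazide | CC1CC2(OCCO2)CC(C)(C)C1=NNS(=O)(=O)c1c(C(C)C)cc(C(C)C)cc1C(C)C
F6 | step 5 | (7,9,9-trimethyl-1,4-dioxaspiro[4.5]dec-7-en-8-yl)lithium | [Li]C1=C(C)CC2(OCCO2)CC1(C)C
F7 | step 7 | methyl (3R)-3-hydroxy-5-oxo-5-(7,9,9-trimethyl-1,4-dioxaspiro[4.5]dec-7-en-8-yl)pentanoate | COC(=O)C[C@H](O)CC(=O)C1=C(C)CC2(OCCO2)CC1(C)C
F8 | step 7 | methyl (3R,5R)-3,5-dihydroxy-5-(7,9,9-trimethyl-1,4-dioxaspiro[4.5]dec-7-en-8-yl)pentanoate | COC(=O)C[C@H](O)C[C@@H](O)C1=C(C)CC2(OCCO2)CC1(C)C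
F9 | step 7 | (4R,6R)-4-hydroxy-6-(7,9,9-trimethyl-1,4-dioxaspiro[4.5]dec-7-en-8-yl)oxan-2-one | O=C1C[C@H](O)C[C@@H](O1)C1=C(C)CC2(OCCO2)CC1(C)C
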